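Its constants are made up; the run is a simulation.

A small charge of protic impurity was what I chose to read these flasks by.

common to all: protic impurity 0.0750 M
- south: starting material 0.25 M; time 1.5 min; everything together in a closed stirred flask, run for 1.5 min
- south-west: starting material 0.25 M (fed, over 1.20 min); time 1.5 min; a stirred flask in which starting material is dosed at a steady rate over 1.20 min without added volume, worked up at 1.5 min
- south-east: starting material 0.25 M; a single well-mixed tank run continuously and read at steady state, 1.5 min in it on average
- west: starting material 0.25 M; one stirred flow tank at steady state, fed with the mixture as stated, mean residence time 15.0 min

    starting material + protic impurity → quenched substrate (k1 = 0.0402 /M/s)
    starting material → product (k2 = 1.46 × 10⁻⁴ /s)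
    starting material + product → 2 product (k3 = 0.0442 /M/s)

- the stated concentrations are those of everything mixed, before any reaction; amounts are the same in each set-up
- the feed brings no volume worth counting
- run time (south): 1.5 min

* the set-up with the highest amount of product at the outlet or at the end, in percent of the starting material put in ("none" if the first two lie within 2 percentage points) (south / south-west / south-east / west / none)
* amount of product at the outlet or at the end, in percent of the starting material put in, south
* amount of product at the outlet or at the end, in percent of the starting material put in, south-west
* amount of product at the outlet or at the end, in percent of the starting material put in, south-east
* amount of product at the outlet or at the end, in percent of the starting material put in, west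

I divided the rate at which product grows by the rate at which protic impurity goes. [Starting material] stands in both, so it cancels, and time with it. What remains is the uncatalysed constant plus the autocatalytic constant times [product], over the impurity constant times [impurity]. Integrating needs two numbers. One is the seed, the [product] at which the two product-making steps run equally fast, 0.00330 M. The other is the autocatalytic constant over the impurity constant, a selectivity factor of 1.10. The rule, for a flask without outflow that starts free of product, dosed or not: [product] is the seed times the charged [impurity] over the [impurity] left, raised to that factor, less one seed.

At the start of south the impurity path used starting material 21 times as fast as the uncatalysed path, so I integrated the impurity step by itself. That put [impurity] at 0.0332 M at 1.5 min, and the rule gave 1.92%.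

My second way kept time: product grows exponentially from the seed with [starting material] held at its charge, which gave 2.25%. The two parted by 0.33 percentage points, and the second cheats: it holds 0.25 M while the impurity step takes 0.0418 M away. I kept the first.

For west I took a steady tank with [starting material] near 0.0251 M and [impurity] quenching 0.0357 M, which left 75.7%. With south-west delayed by half its feed and south-east scored by its tank balance, the winner was west.

The forecast gave 1.9% for south, 0.97% for south-west, 5.7% for south-east and 76% for west, so west, west having a “long enough residence time for autocatalysis to take over”.

The simulation gave 1.89%, 0.966%, 5.68% and 76.0% in that order, with west the best.

South had not come to rest at 1.5 min: 81% of its starting material and 45% of its impurity still stood. At ten times the time, 15.0 min, product stood at 68.9%, a further 67 points, with starting material at 1.90% and impurity at 2.70% of its charge. The seed rule, given those two impurity readings, returns 1.89% and 68.8%.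

In a neighbour flask, south with 1.0 M of starting material, the impurity fell to 3.7% of its charge, and the same seed gives 12.2% of the starting material. The computed flask holds 12.2%.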